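The cyclohexane ring is disconnected at C1–C2. This is the aldol bond between the tertiary carbinol C1 (OH, CO2H) and the CH2 that flanks the C3 oxygen. The key step exploits this β-hydroxycarbonyl pattern C1(OH)–C2H2–C3(O) and the adjacent trans C4/C5 diol. Its precursor is not a carbocycle but a pyranose, the seven-carbon ulosonic acid phosphate DAHP, assembled from D-erythrose 4-phosphate and phosphoenolpyruvate. A dehydroquinate synthase converts it in one operation (oxidation, phosphate elimination, reduction, ring opening, aldol closure) into the carbocycle with quaternary C1 set. A dehydrogenase in the same pot sets C3. The 1,5-lactone then masks O5 and CO2H, so that equatorial 3-OH and axial 4-OH are acylated in turn.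

Key step: step 2

Remark (numbering): quinic acid numbering is used for all carbocycles. C1 bears OH and CO2H, O3 is cis to O4 and to 1-OH, and O5 is trans to O4 and cis to CO2H. The target is therefore the 3-O-caffeoyl-4-O-p-coumaroyl ester of (−)-quinic acid.

Assumption: 1 and 2 are bought as Na/K salts (drawn as free acids). 10 and 13 are taken as catalogue compounds (otherwise one acetylation from caffeic or p-coumaric acid). The enzymes come from standard recombinant expression.

Step 1
Reactants: 1 D-erythrose 4-phosphate; 2 phosphoenolpyruvic acid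
Product: 3 3-deoxy-D-arabino-hept-2-ulosonic acid 7-phosphate (DAHP; 4R,5S,6R, drawn as the α-pyranose hemiketal)
Conditions: DAHP synthase (3-deoxy-7-phosphoheptulonate synthase, EC 2.5.1.54), MnCl2 (cat.), BTP buffer pH 7.0, 25 °C; anion-exchange chromatography
Reagents that add atoms: water, O
Why: Aldol-type C–C coupling by a transferase on its native substrates, in which C3 of 2 adds to one face of the aldehyde of 1 while water replaces phosphate at C2, so the enzyme sets the new 4R carbinol and the two centres of 1 are carried over as C5 and C6.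

Step 2
Reactants: 3 DAHP
Product: 5 (−)-quinic acid, via 3-dehydroquinic acid 4 (not isolated)
Conditions: 3-dehydroquinate synthase (cyclising phosphate lyase, EC 4.2.3.4), NAD+ (cat.), CoCl2 (cat.), MOPS pH 7.5, 25 °C; then quinate dehydrogenase (EC 1.1.1.24), formate dehydrogenase, HCO2Na, same pot; anion exchange
Reagents that add atoms: none
Why: The lyase runs five events on bound 3: its tightly held NAD+ oxidises only 5-OH, the acidified H6 allows syn E1cB loss of the C7 phosphate, the NADH formed returns hydride to C5 with the original configuration, the enol-pyranose hemiketal opens, and the C6–C7 enolate adds to the C2 keto acid. The closest small-molecule reaction type is the Ferrier carbocyclisation of 5-enopyranosides, i.e. an intramolecular aldol addition. The cyclohexane ring closes through the bond C7–C2 of 3 (C2–C1 of the ring) in a 6-(enolendo)-exo-trig mode via a chair with carboxylate, O4 and O5 equatorial. Ring C4 and C5 are carried over from 3; quaternary C1 (1-OH axial, cis to O4) is fixed by that chair as held in the active site, which excludes the C1 epimer open to a free enolate in solution; C3 is then set by the oxidoreductase, which delivers hydride from NADH to one face of the ketone of 4 to give the axial 3R alcohol. The step needs one hydroxyl out of three to be oxidised, one enolate and one carbonyl face: the substrate helps by carrying its only leaving group on C7, β to the transient C5 ketone, and its only ketone electrophile at the distance of a six-membered ring from C7, and the pocket does the rest. Immediate reduction keeps 4 from β-eliminating its 1-OH.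

Step 3
Reactants: 5 (−)-quinic acid
Product: 6 1,5-quinide, (1S,3R,4R,5R)-1,3,4-trihydroxy-6-oxabicyclo[3.2.1]octan-7-one
Conditions: TsOH·H2O (cat.), toluene–DMF, reflux, Dean–Stark
Reagents that add atoms: none
Why: Acid-catalysed lactonisation in which only O5 is cis to the carboxyl group, so a single γ-lactone should form after ring flip and water removal drives it, with no stereocentre touched.

Step 4
Reactants: 6 1,5-quinide
Product: 9 1-O-triethylsilyl-1,5-quinide (3-OH equatorial, 4-OH axial, both free), via 1,5-quinide 3,4-O-phenylboronate 7 (not isolated), via 1-O-triethylsilyl-1,5-quinide 3,4-O-phenylboronate 8 (not isolated)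
Conditions: PhB(OH)2 (1.0 equiv), toluene, reflux, Dean–Stark; evaporate; TESOTf, 2,6-lutidine, CH2Cl2, 0 °C; then pinacol, rt
Reagents that add atoms: phenylboronic acid, OB(O)c1ccccc1 (its B and phenyl stay only in 7 and 8); triethylsilyl trifluoromethanesulfonate, CC[Si](CC)(CC)OS(=O)(=O)C(F)(F)F
Why: Temporary boronic ester protection, in which only the cis O3/O4 pair can form a dioxaborolane, the one free (bridgehead) 1-OH is silylated by the silyl triflate, and transesterification to pinacol releases the diol, with no stereocentre touched.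

Step 5
Reactants: 9 1-O-triethylsilyl-1,5-quinide; 10 (E)-3,4-diacetoxycinnamic acid
Product: 12 3-O-[(E)-3,4-diacetoxycinnamoyl]-1-O-triethylsilyl-1,5-quinide, via (E)-3,4-diacetoxycinnamoyl chloride 11 (not isolated)
Conditions: 10, (COCl)2, DMF (cat.), CH2Cl2, 0 °C to rt, evaporate; then 9, Ph2BOCH2CH2NH2 (10 mol %), iPr2NEt, MeCN, 0 °C to rt
Reagents that add atoms: oxalyl chloride, ClC(=O)C(=O)Cl (supplies only the Cl of 11)
Why: Borinic-acid-catalysed regioselective monoacylation of a cis-1,2-diol, in which the tetracoordinate diphenylborinate of O3/O4 should be acylated at the less hindered equatorial O3 while O1 (silyl ether) and O5 (lactone) are masked, with no stereocentre touched.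

Step 6
Reactants: 12 3-O-acyl quinide; 13 (E)-4-acetoxycinnamic acid
Product: 15 3-O-[(E)-3,4-diacetoxycinnamoyl]-4-O-[(E)-4-acetoxycinnamoyl]-1-O-triethylsilyl-1,5-quinide, via (E)-4-acetoxycinnamoyl chloride 14 (not isolated)
Conditions: 13, (COCl)2, DMF (cat.), CH2Cl2, 0 °C to rt, evaporate; then 12, pyridine, DMAP (cat.), CH2Cl2, 0 °C to rt
Reagents that add atoms: oxalyl chloride, ClC(=O)C(=O)Cl (supplies only the Cl of 14)
Why: DMAP-catalysed acylation of the only remaining free hydroxyl (axial 4-OH), during which the 3-ester already sits in the thermodynamically preferred equatorial position and should not migrate, with no stereocentre touched.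

Step 7
Reactants: 15 fully protected diester lactone
Product: 16 3-O-(E)-caffeoyl-4-O-(E)-p-coumaroyl-(−)-quinic acid, (1R,3R,4S,5R) (target)
Conditions: 1 M aq HCl–THF (1:1), rt, HPLC control; lyophilise, reversed-phase chromatography
Reagents that add atoms: water, O
Why: Acid-catalysed hydrolysis should remove the TES ether and the three activated aryl acetates and open the strained γ-lactone, while the conjugated cinnamate esters react slowest and acid, unlike base, does not promote acyl migration to the freed 5-OH; only acyl–O and Si–O bonds break, so no stereocentre is touched.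

Compound list
1 | D-erythrose 4-phosphate (2R,3R) | O=C[C@H](O)[C@H](O)COP(=O)(O)O | starting material
2 | phosphoenolpyruvic acid | C=C(OP(=O)(O)O)C(=O)O | starting material
3 | 3-deoxy-D-arabino-hept-2-ulosonic acid 7-phosphate (DAHP), α-pyranose | OP(=O)(O)OC[C@H]1O[C@@](O)(C(=O)O)C[C@@H](O)[C@@H]1O | intermediate
4 | 3-dehydroquinic acid, (1R,3R,4S)-1,3,4-trihydroxy-5-oxocyclohexane-1-carboxylic acid | O[C@H]1[C@H](O)C[C@](O)(C(=O)O)CC1=O | intermediate
5 | (−)-quinic acid, (1S,3R,4S,5R) | O[C@H]1[C@H](O)C[C@](O)(C(=O)O)C[C@H]1O | intermediate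
6 | 1,5-quinide | O[C@H]1[C@H]2C[C@](O)(C(=O)O2)C[C@H]1O | intermediate
7 | 1,5-quinide 3,4-O-phenylboronate | c1ccc(cc1)B4O[C@H]2[C@H]3C[C@](O)(C(=O)O3)C[C@H]2O4 | intermediate
8 | 1-O-triethylsilyl-1,5-quinide 3,4-O-phenylboronate | c1ccc(cc1)B4O[C@H]2[C@H]3C[C@](O[Si](CC)(CC)CC)(C(=O)O3)C[C@H]2O4 | intermediate
9 | 1-O-triethylsilyl-1,5-quinide | O[C@H]1[C@H]2C[C@](O[Si](CC)(CC)CC)(C(=O)O2)C[C@H]1O | intermediate
10 | (E)-3,4-diacetoxycinnamic acid | CC(=O)Oc1ccc(/C=C/C(=O)O)cc1OC(C)=O | starting material
11 | (E)-3,4-diacetoxycinnamoyl chloride | CC(=O)Oc1ccc(/C=C/C(=O)Cl)cc1OC(C)=O | intermediate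
12 | 3-O-[(E)-3,4-diacetoxycinnamoyl]-1-O-triethylsilyl-1,5-quinide | O[C@H]1[C@H]2C[C@](O[Si](CC)(CC)CC)(C(=O)O2)C[C@H]1OC(=O)/C=C/c1ccc(OC(C)=O)c(OC(C)=O)c1 | intermediate
13 | (E)-4-acetoxycinnamic acid | CC(=O)Oc1ccc(/C=C/C(=O)O)cc1 | starting material
14 | (E)-4-acetoxycinnamoyl chloride | CC(=O)Oc1ccc(/C=C/C(=O)Cl)cc1 | intermediate
15 | 3-O-[(E)-3,4-diacetoxycinnamoyl]-4-O-[(E)-4-acetoxycinnamoyl]-1-O-triethylsilyl-1,5-quinide | O=C(/C=C/c1ccc(OC(C)=O)cc1)O[C@H]1[C@H]2C[C@](O[Si](CC)(CC)CC)(C(=O)O2)C[C@H]1OC(=O)/C=C/c1ccc(OC(C)=O)c(OC(C)=O)c1 | intermediate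
16 | 3-O-(E)-caffeoyl-4-O-(E)-p-coumaroyl-(−)-quinic acid | O=C(/C=C/c1ccc(O)cc1)O[C@H]1[C@H](O)C[C@](O)(C(=O)O)C[C@H]1OC(=O)/C=C/c1ccc(O)c(O)c1 | target

Total step count: 7. Longest linear sequence: 7 steps (1 to 16); 10 and 13 enter as bought building blocks.

Steps most likely to fail

1. Step 5, loss of site selectivity. In the rigid bicycle the borinate may discriminate poorly between O3 and O4, or a second acylation may follow the first.
   - The fallback blocks O3 and reverses the order of acylation. It sets out from 9 and comes back at 15.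
   - TESCl/imidazole should silylate the equatorial 3-OH to give 1,3-bis-O-triethylsilyl-1,5-quinide F1.
   - Acid chloride 14 with pyridine/DMAP then acylates the only free hydroxyl to give 4-O-[(E)-4-acetoxycinnamoyl]-1,3-bis-O-triethylsilyl-1,5-quinide F2.
   - AcOH–THF–H2O at 0 °C should cleave the secondary 3-O-silyl ether faster than the bridgehead one, under acidic conditions that disfavour 4-to-3 migration. This gives 4-O-[(E)-4-acetoxycinnamoyl]-1-O-triethylsilyl-1,5-quinide F3.
   - Acid chloride 11 with pyridine at −20 °C esterifies the freed equatorial 3-OH and gives 15.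

2. Step 6, sluggish acylation of the axial, doubly flanked 4-OH. This leaves time for DMAP to shuttle acetyl groups from the aryl acetates onto O4.
   - The fallback uses a small neutral acyl donor and builds the alkene afterwards. It sets out from 12 and comes back at 16.
   - Meldrum's acid in refluxing toluene (acylketene, no base) should give the 4-O-malonyl half ester of 12 F4.
   - Knoevenagel–Doebner condensation with 4-hydroxybenzaldehyde (pyridine, β-alanine) gives, with decarboxylation, 3-O-[(E)-3,4-diacetoxycinnamoyl]-4-O-[(E)-p-coumaroyl]-1-O-triethylsilyl-1,5-quinide F5.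
   - The conditions of step 7 convert F5 into 16.

3. Step 4, premature loss of the boronate. Exchange with traces of water or with the triflate medium may occur before silylation is complete, so that silicon is delivered to O3 as well.
   - The fallback uses an isolable acetal that is removed by hydrogenolysis. It sets out from 5, bypasses 6 and comes back at 9.
   - Benzaldehyde, TsOH and toluene under Dean–Stark conditions should form lactone and acetal together to give 3,4-O-benzylidene-1,5-quinide F6.
   - TESOTf/2,6-lutidine gives 3,4-O-benzylidene-1-O-triethylsilyl-1,5-quinide F7.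
   - H2, Pd(OH)2/C in EtOAc cleaves the acetal at a stage without alkenes and gives 9.

Further compounds
F1 | step 5 | 1,3-bis-O-triethylsilyl-1,5-quinide | O[C@H]1[C@H]2C[C@](O[Si](CC)(CC)CC)(C(=O)O2)C[C@H]1O[Si](CC)(CC)CC
F2 | step 5 | 4-O-[(E)-4-acetoxycinnamoyl]-1,3-bis-O-triethylsilyl-1,5-quinide | O=C(/C=C/c1ccc(OC(C)=O)cc1)O[C@H]1[C@H]2C[C@](O[Si](CC)(CC)CC)(C(=O)O2)C[C@H]1O[Si](CC)(CC)CC
F3 | step 5 | 4-O-[(E)-4-acetoxycinnamoyl]-1-O-triethylsilyl-1,5-quinide | O=C(/C=C/c1ccc(OC(C)=O)cc1)O[C@H]1[C@H]2C[C@](O[Si](CC)(CC)CC)(C(=O)O2)C[C@H]1O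
F4 | step 6 | 4-O-malonyl half ester of 12 | OC(=O)CC(=O)O[C@H]1[C@H]2C[C@](O[Si](CC)(CC)CC)(C(=O)O2)C[C@H]1OC(=O)/C=C/c1ccc(OC(C)=O)c(OC(C)=O)c1
F5 | step 6 | 3-O-[(E)-3,4-diacetoxycinnamoyl]-4-O-[(E)-p-coumaroyl]-1-O-triethylsilyl-1,5-quinide | O=C(/C=C/c1ccc(O)cc1)O[C@H]1[C@H]2C[C@](O[Si](CC)(CC)CC)(C(=O)O2)C[C@H]1OC(=O)/C=C/c1ccc(OC(C)=O)c(OC(C)=O)c1
F6 | step 4 | 3,4-O-benzylidene-1,5-quinide (acetal carbon: either epimer) | c1ccc(cc1)C4O[C@H]2[C@H]3C[C@](O)(C(=O)O3)C[C@H]2O4
F7 | step 4 | 3,4-O-benzylidene-1-O-triethylsilyl-1,5-quinide (acetal carbon: either epimer) | c1ccc(cc1)C4O[C@H]2[C@H]3C[C@](O[Si](CC)(CC)CC)(C(=O)O3)C[C@H]2O4
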